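The readings were computed with constants of no real substance, and the scatter is random.

Time runs through the readings below, so the first question of this examination is which number about a flask can be had without it. L is fed at a steady rate into E, and the flask holds two mono adducts, Q and G, and the bis adduct Z.

| flask | L | E | remark | time |
|---|---|---|---|---|
| south | 0.29 M (fed, over 8.0 min) | 0.73 M | run made earlier |  |
| north-east | 0.29 M (fed, over 8.0 min) | 1.1 M | run made earlier |  |
| flask | 0.29 M (fed, over 8.0 min) | 0.522 M |  | 8.0 min |

- south (time / min: L / %, Q / %, G / %): 1.33: 14.5, 1.8, 1.0; 2.50: 24.0, 4.0, 2.8; 4.00: 33.1, 7.7, 8.3; 5.00: 38.9, 9.9, 11.0; 6.00: 43.0, 13.3, 15.9; 8.00: 51.2, 20.1, 23.9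
- north-east (time / min: L / %, Q / %, G / %): 1.33: 13.4, 1.2, 0.6; 2.50: 21.3, 3.9, 5.5; 4.00: 27.2, 9.3, 11.4; 5.00: 31.7, 13.1, 14.5; 6.00: 34.3, 16.6, 18.3; 8.00: 39.0, 25.2, 27.9

(standard deviation of a reading: 0.5 percentage points)

1. the L standing at 8.0 min, as a percentage of the L charged
2. the Q standing at 8.0 min, as a percentage of the L charged
3. the G standing at 8.0 min, as a percentage of the L charged
4. the Z standing at 8.0 min, as a percentage of the L charged

What do you carry from run to run?

The Q share: the fraction of the two mono adducts that is Q, the selectivity between the two sites. Suppose Q and G each form from one L and one E. Then each rate carries the same L and the same E, so dividing one rate by the other drops both, and time with them. What stays is a ratio of two constants, as with two parallel drains on one tank.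

What do the runs give?

At 8.00 min, south reads 45.7% and north-east 47.5%. Pooled, they give 46.7%, the Q share.

Z draws on both adducts. Couldn't that bend the share with time?

It could, if Z took one adduct faster. But from 4.00 min to 8.00 min south goes from 48.1% to 45.7%, and north-east from 44.9% to 47.5%. These are opposite ways, on small early amounts with a scatter of 0.5 percentage points, so I read no drift.

This flask has less E than either run. Isn't that extrapolation?

In E it is. But between the runs E rises by a factor 1.51 and the share at 8.00 min moves by 1.8 points, which I can't tell from the scatter of the readings, as a quotient without E would show. So I commit to Q being 46.7% of the mono adducts in this flask at 8.0 min. The share says nothing of how much mono adduct there is.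

The forecast gives 61.5% of L, 16.7% of Q, 19.2% of G and 2.6% of Z, holding “so Q takes about 46–47% of the mono adduct”.

The flask gives 60.6% of L, 17.2% of Q, 19.4% of G and 2.80% of Z.

    L + E → Q (k = 0.00240 M⁻¹ s⁻¹)
    L + E → G (k = 0.00270 M⁻¹ s⁻¹)
    E + Q → Z (k = 9.30 × 10⁻⁴ M⁻¹ s⁻¹)
    E + G → Z (k = 9.20 × 10⁻⁴ M⁻¹ s⁻¹)

In this flask the Q share comes to 47.0%, and 46.7% of the Q and G standing gives 17.1% of Q against 17.2%. Part of why G stands at 19.4% in this flask is the drawn-out feeding of L together with the time allowed: without the drawn-out feeding it holds 30.0%, and left ten times as long it holds 28.1%. The neighbour flask with a quarter of the E still holds 87.6% of L, and there 46.7% of its mono adducts gives 5.66% of Q against the 5.71% it holds.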